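## Analysis of the target

CNP0154047.1 is a stilbenoid trimer built on a fully substituted benzene, ring B (B1 bears O1, B2 is the only CH, B3 bears O3, B4 bears Ce, B5 bears the CH2 group, B6 bears Cb). Three rings are fused to it: dihydrobenzofuran 1 (O1, Ca, Cb, B6, B1), dihydrobenzofuran 2 (O3, Cf, Ce, B4, B3) and a seven-membered carbocycle (B4, B5, CH2, Cd, C1, C6, Ce) that shares C1–C6 with the resorcinol ring C. All five stereocentres are R. The aryl groups on Ca/Cb are trans, those on Cf/Ce are trans, and on the seven-membered ring the 2,4-dihydroxyphenyl group on Cd (ring E) is trans to Cf. The two dihydrobenzofurans have the same constitution and the same configuration: without the Cd–C1 bond, a twofold axis through B2 and B5 exchanges them, so ring C and the free 3,5-dihydroxyphenyl ring on Cb (ring D) are equivalent until the seven-membered ring closes. Sensitive features are the eight phenols, three strongly nucleophilic resorcinol rings, and the benzylic ether bonds Ca–O1 and Cf–O3, which ionise under acid because each carbon carries a 4-oxygenated phenyl group. The difficulties are the hexasubstituted ring B (B4 must be told from B2), absolute control in two dihydrobenzofurans that cannot steer each other, and the configuration of Cd. The route rests on one feature: dihydrobenzofuran 1, with oxygens on B1, B3 and B5, is a ring-contracted 5,7-dioxygenated flavanone. Flavanone C2 is Ca (already bearing its aryl group and O1), C3 is Cb, and B6 is the ring carbon that moves from C4 to C3. The old carbonyl carbon remains as a carboxyl group on Cb, exactly where ring D must be attached. The same holds for dihydrobenzofuran 2 at B4.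

## Retrosynthetic reasoning

**33 ⇒ 32.** The eight phenols are carried as methyl ethers and freed last, since free resorcinols would not survive the oxidative and Lewis-acidic steps. Under the Lewis acid the only other labile bonds are Ca–O1 and Cf–O3; if they open they re-close trans because Cb and Ce stay fixed.

**32 ⇒ 31 (Cd–C1).** Cd is the carbon of a cation stabilised by the ortho and para methoxy groups of ring E, and C1 lies ortho and para to the two methoxy groups of ring C. In stilbene 31 the two 3,5-dimethoxyphenyl rings are exchanged by the twofold axis, so closure onto either gives the same compound and no regiochemical question arises. That is why the cut is made here and not at Ce–C6 or B5–CH2. The forward reaction must protonate the alkene carbon next to B5, close the seven-membered ring, and let the rigid framework set Cd.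

**31 ⇒ 28 + 30 (B5–CH).** The phloroglucinol pattern leaves an oxygen on B5; as triflate 28 it is the electrophile for the alkenylboronate 30, made from alkyne 29. Triflate 28 comes from phenol 27, and 27 from tosylate 26. The B5 oxygen travels as a tosylate because the earlier steps need a group there that is neither an ether nor a reactive pseudohalide.

**26 ⇒ 22 + 25 (Cb–aryl and Ce–aryl).** The two carboxyl groups of 20 are the former flavanone carbonyl carbons. Both are exchanged for 3,5-dimethoxyphenyl rings in one twofold decarboxylative arylation of the redox-active ester 22 (from acid 21) with arylzinc 25 (from bromide 23 via 24). Doing this late keeps every resorcinol ring away from the two oxidative ring contractions. Because the coupling passes through radicals at Cb and Ce, their final configuration is set here, by the aryl groups on Ca and Cf.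

**20 ⇒ 17 ⇒ 16 + 5 (Ce–B4, then Cf–aryl).** Dihydrobenzofuran 2 is made as dihydrobenzofuran 1 was: ring contraction of flavanone 17, which comes from chromone 16 and boronic acid 5 under catalyst control. Chromone 16 needs an acetyl group on B4 and a free hydroxyl on B3 (14). Only the B5 phenol of 10 has a single free ortho position, B4, so it directs the acetyl group there (12). It is then tosylated (13) so that chelation to the acetyl group frees the B3 oxygen alone (14). With only O3 free, the pyranone can close only on O3.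

**10 ⇐ 9 ⇒ 6 (Cb–B6, the key disconnection).** Flavanone 6 already holds Ca–O1 and the Ca–aryl bond with Ca configured. Cb–B6 then forms within the molecule by a 1,2-shift that places the carboxyl group trans to the Ca aryl group. Cutting O1–Ca or Ca–Cb instead would require separate control of both centres.

**6 ⇒ 4 + 5 (Ca–aryl).** Ca is set on the flat chromone 4 by an enantioselective conjugate addition of 5. Chromone 4 comes in two steps from acetophenone 1 through the mono-benzyl ether 2.

## Alternatives that were turned down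

**Alternative 1:** Ring B would be made last. Four of its bonds (B5–B6, B6–B1, B2–B3, B3–B4) are cut, giving diazomethyl ketone A1, in which the seven-membered ring with Cd, Ce and a silylated Cf carbinol already exists, and silyloxyalkyne A2. On irradiation A1 would lose nitrogen and rearrange to a vinylketene; A2 would add to it, the cyclobutenone would open, and the dienylketene would close to phenol A3 (photochemical vinylketene benzannulation).
- For: the carbocycle and Cd, Ce, Cf are settled before the crowded arene exists; the two new ring-B oxygens come out differentiated; B2 versus B4 never arises. On securing the seven-membered ring and Cd early it is stronger than the chosen route.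
- Against: A3 still has hydrogen at B6. All of dihydrobenzofuran 1 (Cb–B6, Ca–Cb, Ca–O1, two stereocentres) must be added afterwards next to the seven-membered ring with nothing in A3 to control it. A1 is itself a long enantioselective synthesis, and the final electrocyclisation must form B3–B4 beside the branched Ce.
- Comparison: the chosen route starts from a ring B that already carries its three oxygens and builds both dihydrobenzofurans with the same catalytic addition and rearrangement. Cd comes late, but it is then set on a rigid tetracyclic framework.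

**Alternative 2:** Both benzylic aryl bonds (Cb–ring D and Ce–C6) are cut in a bis-coumarin, A4. Rh(acac)(C2H4)2 with one Segphos enantiomer would add boronic acid A5 to both coumarin rings (Hayashi–Miyaura reaction), giving the C2-symmetric bis(dihydrocoumarin) A6.
- For: it uses the same twofold symmetry; one catalytic step makes two C–C bonds and two stereocentres; doubling raises the enantiomeric purity of the major diastereomer. It sets Cb and Ce by catalyst more directly than the chosen route, where they follow from Ca and Cf.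
- Against: each lactone of A6 has two carbons between the ring oxygen and the benzylic centre where the target has one. One carbon must be excised and Ca (Cf) created with its aryl group and C–O bond. This passes through α,α-diaryl carbonyl compounds whose acidic methine hydrogen is the stereocentre just made, and it must be done twice. Both additions also occur peri to the same ester-bearing B5.
- Comparison: in the chosen route the ring has the right size and Ca has its aryl group and oxygen from the start. The surplus carbon leaves as CO2 in the step that brings in ring D.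

**Alternative 3:** Ca–Cb and Cf–Ce are cut. In bis(aryldiazoacetate) A7 the divalent rhodium carboxylate Rh2(S-PTTL)4 would turn each diazo group into a carbene that inserts into a benzylic C–H of the neighbouring 4-methoxybenzyl ether; methoxide in the same flask would epimerise the cis esters to the trans,trans diester A8.
- For: both dihydrobenzofurans and four stereocentres come from one operation, and A8 corresponds to diester 20 of the chosen route with the B5 carbon already present. On step economy and convergence this alternative is clearly stronger.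
- Against: both carbenes sit on a hexasubstituted ring, each flanked by the ether and by the same B5 substituent. A7 needs a twofold diazo transfer onto doubly ortho-substituted arylacetates. Attack of the carbene on the ether oxygen (oxonium ylide, then benzyl shift) competes with C–H insertion, and any shortfall counts twice.
- Comparison: the chosen route is longer, but each C–C bond is formed by a reaction known on flavonoids or on simple secondary acids. The absolute configuration is set on unhindered chromones, and the starting materials are a phloroacetophenone ether and two simple aryl reagents.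

Key step: step 4

Assumption: (S)-t-BuPyOX is taken to deliver the aryl group to the chromone face that gives the 2R flavanone, as its sense of induction with 3-substituted cyclohexenones implies; if the opposite sense were found, the R ligand would be used in steps 3 and 10. Compounds 1 and 29 are taken as purchasable.

## Route

Step 1
Reactants: 1 2′,6′-dihydroxy-4′-methoxyacetophenone
Product: 2 2′-benzyloxy-6′-hydroxy-4′-methoxyacetophenone
Conditions: BnBr (1.05 equiv), K2CO3, acetone, 56 °C
Reagents that add atoms: benzyl bromide, BrCc1ccccc1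
Why: Williamson ether synthesis; after the first alkylation the remaining phenol is held in a hydrogen bond to the ketone and is far less nucleophilic, so mono-benzylation is expected with one equivalent of bromide.

Step 2
Reactants: 2 2′-benzyloxy-6′-hydroxy-4′-methoxyacetophenone
Product: 4 5-benzyloxy-7-methoxy-4H-chromen-4-one, via enaminone 3 (not isolated)
Conditions: Me2NCH(OMe)2, toluene, 100 °C; then conc. HCl, CH2Cl2, 40 °C
Reagents that add atoms: N,N-dimethylformamide dimethyl acetal, COC(OC)N(C)C
Why: Enaminone route to chromones: the methyl ketone condenses with the amide acetal, and acid then drives conjugate addition of the phenol and loss of dimethylamine; both ethers are inert.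

Step 3
Reactants: 4 5-benzyloxy-7-methoxy-4H-chromen-4-one; 5 4-methoxyphenylboronic acid
Product: 6 (2R)-5-benzyloxy-7-methoxy-2-(4-methoxyphenyl)chroman-4-one
Conditions: Pd(OCOCF3)2 (5 mol%), (S)-t-BuPyOX (6 mol%), NH4PF6 (30 mol%), H2O (5 equiv), ClCH2CH2Cl, 60 °C
Reagents that add atoms: none
Why: Divalent-palladium-catalysed asymmetric conjugate addition of an arylboronic acid to a chromone: transmetalation gives an arylpalladium species that inserts the C2=C3 bond, and water cleaves the palladium enolate. The tert-butyl group of the pyridine-oxazoline ligand selects the enone face, setting Ca as R, and the base-free medium avoids opening to the chalcone.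

Step 4
Reactants: 6 (2R)-5-benzyloxy-7-methoxy-2-(4-methoxyphenyl)chroman-4-one
Product: 9 methyl (2R,3R)-4-benzyloxy-6-methoxy-2-(4-methoxyphenyl)-2,3-dihydrobenzofuran-3-carboxylate (trans), via enol ether 7 (not isolated), via orthoester 8 (not isolated)
Conditions: PhI(OAc)2 (1.3 equiv), HC(OMe)3, conc. H2SO4, MeOH, 0 → 25 °C; then H2O
Reagents that add atoms: trimethyl orthoformate, COC(OC)OC (ester methoxy group); water, O (ester carbonyl oxygen)
Why: Acid and orthoformate convert ketone 6 into enol ether 7. C3 of 7 attacks the trivalent iodine of PhI(OAc)2 on the face opposite the pseudo-equatorial aryl group on C2, and methanol adds to the C4 oxocarbenium ion. The C3–I bond is then antiperiplanar to C4–B6, so B6 shifts from C4 to C3 as iodobenzene leaves, and the dialkoxycarbenium ion is trapped as orthoester 8, which water hydrolyses to ester 9. The closest known reaction is the oxidative rearrangement of flavanones and of aryl alkyl ketones by trivalent iodine or Tl(NO3)3 in trimethyl orthoformate. The furan ring is closed by C–C bond formation (Cb–B6) through contraction of the pyranone, not by C–O bond formation; O1–Ca is untouched. Cb is set by Ca: anti iodination followed by inversion at C3 puts the carboxyl carbon trans to the aryl group (2R,3R), which is also the more stable epimer. The step needs B6 to migrate in preference to the C2 aryl group (isoflavone) or to loss of a proton (flavone); the ketal pathway places the charge on a C4 bearing two methoxy groups, and B6 has alkoxy donors at both ortho positions and the para position.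

Step 5
Reactants: 9 methyl (2R,3R)-4-benzyloxy-6-methoxy-2-(4-methoxyphenyl)-2,3-dihydrobenzofuran-3-carboxylate
Product: 10 methyl (2R,3R)-4-hydroxy-6-methoxy-2-(4-methoxyphenyl)-2,3-dihydrobenzofuran-3-carboxylate
Conditions: H2 (1 atm), 10% Pd/C, EtOAc/MeOH, 25 °C
Reagents that add atoms: none
Why: Hydrogenolysis of the aryl benzyl ether; the cyclic benzylic Ca–O1 bond cleaves far more slowly and the ester is inert. The freed B5 phenol cannot lactonise onto the Cb ester because the lactone would have to share the Cb–B6 bond with the dihydrofuran ring.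

Step 6
Reactants: 10 methyl (2R,3R)-4-hydroxy-6-methoxy-2-(4-methoxyphenyl)-2,3-dihydrobenzofuran-3-carboxylate
Product: 12 methyl (2R,3R)-5-acetyl-4-hydroxy-6-methoxy-2-(4-methoxyphenyl)-2,3-dihydrobenzofuran-3-carboxylate, via difluoroboron chelate 11 (not isolated)
Conditions: Ac2O, BF3·OEt2, CH2Cl2, 0 → 25 °C; then NaOAc, MeOH/H2O, 50 °C
Reagents that add atoms: acetic anhydride, CC(=O)OC(C)=O
Why: BF3-mediated ortho-acylation of a phenol (O-acylation and Fries-type shift). B4 is the only free ortho position of the B5 phenol and lies between two oxygen donors; formation of chelate 11 favours it over B2, and the anisyl ring is much less nucleophilic.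

Step 7
Reactants: 12 methyl (2R,3R)-5-acetyl-4-hydroxy-6-methoxy-2-(4-methoxyphenyl)-2,3-dihydrobenzofuran-3-carboxylate
Product: 13 methyl (2R,3R)-5-acetyl-6-methoxy-2-(4-methoxyphenyl)-4-(4-methylphenylsulfonyloxy)-2,3-dihydrobenzofuran-3-carboxylate
Conditions: TsCl, K2CO3, acetone, 56 °C
Reagents that add atoms: p-toluenesulfonyl chloride, Cc1ccc(S(=O)(=O)Cl)cc1
Why: Sulfonylation of the phenol. A tosylate is chosen because its oxygen is not basic enough to be cleaved by BCl3, and because it should withstand the amide acetal, acid, trivalent iodine, cold hydroxide and bipyridine-ligated nickel of steps 8–15.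

Step 8
Reactants: 13 methyl (2R,3R)-5-acetyl-6-methoxy-2-(4-methoxyphenyl)-4-(4-methylphenylsulfonyloxy)-2,3-dihydrobenzofuran-3-carboxylate
Product: 14 methyl (2R,3R)-5-acetyl-6-hydroxy-2-(4-methoxyphenyl)-4-(4-methylphenylsulfonyloxy)-2,3-dihydrobenzofuran-3-carboxylate
Conditions: BCl3 (1.5 equiv), CH2Cl2, −78 → 0 °C; then H2O
Reagents that add atoms: none
Why: Chelation-controlled demethylation: BCl3 binds the acetyl oxygen and the neighbouring B3 methoxy oxygen in a six-membered chelate and chloride removes that methyl group. The anisyl ether, the ester and the sulfonate have no such chelate and are left at low temperature.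

Step 9
Reactants: 14 methyl (2R,3R)-5-acetyl-6-hydroxy-2-(4-methoxyphenyl)-4-(4-methylphenylsulfonyloxy)-2,3-dihydrobenzofuran-3-carboxylate
Product: 16 methyl (2R,3R)-2-(4-methoxyphenyl)-5-oxo-4-(4-methylphenylsulfonyloxy)-2,3-dihydro-5H-furo[3,2-g]chromene-3-carboxylate, via enaminone 15 (not isolated)
Conditions: Me2NCH(OMe)2, toluene, 100 °C; then conc. HCl, CH2Cl2, 40 °C
Reagents that add atoms: N,N-dimethylformamide dimethyl acetal, COC(OC)N(C)C
Why: Enaminone route to chromones as in step 2; the B3 hydroxyl is the only free phenol, so the pyranone must close on O3.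

Step 10
Reactants: 16 methyl (2R,3R)-2-(4-methoxyphenyl)-5-oxo-4-(4-methylphenylsulfonyloxy)-2,3-dihydro-5H-furo[3,2-g]chromene-3-carboxylate; 5 4-methoxyphenylboronic acid
Product: 17 methyl (2R,3R,7R)-2,7-bis(4-methoxyphenyl)-5-oxo-4-(4-methylphenylsulfonyloxy)-2,3,6,7-tetrahydro-5H-furo[3,2-g]chromene-3-carboxylate
Conditions: Pd(OCOCF3)2 (10 mol%), (S)-t-BuPyOX (12 mol%), NH4PF6 (30 mol%), H2O (5 equiv), ClCH2CH2Cl, 60 °C
Reagents that add atoms: none
Why: Same divalent-palladium conjugate addition as step 3. The existing centres are remote on the other side of ring B, so the ligand alone decides the face, and the same ligand enantiomer sets Cf as R.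

Step 11
Reactants: 17 methyl (2R,3R,7R)-2,7-bis(4-methoxyphenyl)-5-oxo-4-(4-methylphenylsulfonyloxy)-2,3,6,7-tetrahydro-5H-furo[3,2-g]chromene-3-carboxylate
Product: 20 dimethyl (2R,3R,5R,6R)-2,6-bis(4-methoxyphenyl)-4-(4-methylphenylsulfonyloxy)-2,3,5,6-tetrahydrobenzo[1,2-b:5,4-b′]difuran-3,5-dicarboxylate, via enol ether 18 (not isolated), via orthoester 19 (not isolated)
Conditions: PhI(OAc)2 (1.3 equiv), HC(OMe)3, conc. H2SO4, MeOH, 0 → 25 °C; then H2O
Reagents that add atoms: trimethyl orthoformate, COC(OC)OC (ester methoxy group); water, O (ester carbonyl oxygen)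
Why: Second oxidative ring contraction, as in step 4: B4, with O3 ortho and O1 para, shifts from the ketal carbon to the iodinated carbon, giving the trans ester at Ce. No resorcinol ring is yet present to compete for the oxidant, and the product is C2-symmetric.

Step 12
Reactants: 20 dimethyl (2R,3R,5R,6R)-2,6-bis(4-methoxyphenyl)-4-(4-methylphenylsulfonyloxy)-2,3,5,6-tetrahydrobenzo[1,2-b:5,4-b′]difuran-3,5-dicarboxylate
Product: 21 (2R,3R,5R,6R)-2,6-bis(4-methoxyphenyl)-4-(4-methylphenylsulfonyloxy)-2,3,5,6-tetrahydrobenzo[1,2-b:5,4-b′]difuran-3,5-dicarboxylic acid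
Conditions: LiOH, THF/H2O, 25 → 40 °C; then 1 M HCl
Reagents that add atoms: lithium hydroxide, [Li+].[OH-] (hydroxyl oxygen of each acid)
Why: Ester saponification. The trans esters are the more stable epimers, so enolisation changes nothing, and ring opening of the enolate by loss of the β-aryloxide is the reverse of a disfavoured 5-endo-trig closure. The aryl tosylate needs hot alkali to cleave.

Step 13
Reactants: 21 (2R,3R,5R,6R)-2,6-bis(4-methoxyphenyl)-4-(4-methylphenylsulfonyloxy)-2,3,5,6-tetrahydrobenzo[1,2-b:5,4-b′]difuran-3,5-dicarboxylic acid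
Product: 22 bis(1,3-dioxoisoindolin-2-yl) (2R,3R,5R,6R)-2,6-bis(4-methoxyphenyl)-4-(4-methylphenylsulfonyloxy)-2,3,5,6-tetrahydrobenzo[1,2-b:5,4-b′]difuran-3,5-dicarboxylate
Conditions: N-hydroxyphthalimide, i-PrN=C=N-i-Pr, DMAP (cat.), CH2Cl2, 25 °C
Reagents that add atoms: N-hydroxyphthalimide, O=C1N(O)C(=O)c2ccccc12
Why: Steglich-type esterification to the redox-active N-acyloxyphthalimides; the product is used directly, and epimerisation at Cb or Ce is irrelevant because both centres are re-formed in step 15.

Step 14
Reactants: 23 1-bromo-3,5-dimethoxybenzene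
Product: 25 (3,5-dimethoxyphenyl)zinc chloride (THF solution), via arylmagnesium bromide 24 (not isolated)
Conditions: Mg, LiCl, THF, 25 °C; then ZnCl2, THF, 0 → 25 °C
Reagents that add atoms: zinc chloride, Cl[Zn]Cl
Why: Magnesium insertion into the aryl bromide followed by transmetalation to zinc gives the mild aryl nucleophile for step 15.

Step 15
Reactants: 22 bis(1,3-dioxoisoindolin-2-yl) diester; 25 (3,5-dimethoxyphenyl)zinc chloride
Product: 26 (2R,3R,5R,6R)-3,5-bis(3,5-dimethoxyphenyl)-2,6-bis(4-methoxyphenyl)-2,3,5,6-tetrahydrobenzo[1,2-b:5,4-b′]difuran-4-yl 4-methylbenzenesulfonate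
Conditions: NiCl2(glyme) (40 mol%), 4,4′-di-tert-butyl-2,2′-bipyridine (80 mol%), 25 (6 equiv), THF/DMF, 25 °C
Reagents that add atoms: none
Why: Nickel-catalysed decarboxylative Negishi-type arylation of redox-active esters: electron transfer from low-valent nickel to each N-acyloxyphthalimide releases CO2 and phthalimide anion and leaves a secondary benzylic radical at Cb (Ce). The radical is captured by the arylnickel species formed from 25, and reductive elimination forms the C–aryl bond on the face opposite the neighbouring 4-methoxyphenyl group, which should give the trans,trans product with Cb and Ce both R. The hindered aryl tosylate is not activated by bipyridine-ligated nickel at 25 °C.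

Step 16
Reactants: 26 (2R,3R,5R,6R)-3,5-bis(3,5-dimethoxyphenyl)-2,6-bis(4-methoxyphenyl)-2,3,5,6-tetrahydrobenzo[1,2-b:5,4-b′]difuran-4-yl 4-methylbenzenesulfonate
Product: 27 (2R,3R,5R,6R)-3,5-bis(3,5-dimethoxyphenyl)-2,6-bis(4-methoxyphenyl)-2,3,5,6-tetrahydrobenzo[1,2-b:5,4-b′]difuran-4-ol
Conditions: KOH, t-BuOH/toluene/H2O, 80 °C; then 1 M HCl
Reagents that add atoms: none
Why: Hydroxide attacks the sulfur of the aryl sulfonate (S–O cleavage). No primary alkoxide is present that could form an alkylating tosylate ester, and methyl ethers and dihydrobenzofurans are stable to alkali.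

Step 17
Reactants: 27 (2R,3R,5R,6R)-3,5-bis(3,5-dimethoxyphenyl)-2,6-bis(4-methoxyphenyl)-2,3,5,6-tetrahydrobenzo[1,2-b:5,4-b′]difuran-4-ol
Product: 28 (2R,3R,5R,6R)-3,5-bis(3,5-dimethoxyphenyl)-2,6-bis(4-methoxyphenyl)-2,3,5,6-tetrahydrobenzo[1,2-b:5,4-b′]difuran-4-yl trifluoromethanesulfonate
Conditions: Tf2O, pyridine, CH2Cl2, 0 → 25 °C
Reagents that add atoms: trifluoromethanesulfonic anhydride, O=S(=O)(OS(=O)(=O)C(F)(F)F)C(F)(F)F
Why: O-Triflation of the phenol turns the B5 oxygen into a leaving group for palladium; the small, highly electrophilic anhydride reaches the phenol although both ortho positions are substituted.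

Step 18
Reactants: 29 1-ethynyl-2,4-dimethoxybenzene
Product: 30 2-[(E)-2-(2,4-dimethoxyphenyl)ethenyl]-4,4,5,5-tetramethyl-1,3,2-dioxaborolane
Conditions: pinacolborane, Cp2Zr(H)Cl (10 mol%), Et3N (10 mol%), 60 °C
Reagents that add atoms: pinacolborane, [H]B1OC(C)(C)C(C)(C)O1
Why: Zirconium-hydride-catalysed syn-hydroboration of a terminal alkyne places boron on the terminal carbon and gives the E-alkenylboronate.

Step 19
Reactants: 28 aryl triflate; 30 2-[(E)-2-(2,4-dimethoxyphenyl)ethenyl]-4,4,5,5-tetramethyl-1,3,2-dioxaborolane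
Product: 31 (2R,3R,5R,6R)-4-[(E)-2-(2,4-dimethoxyphenyl)ethenyl]-3,5-bis(3,5-dimethoxyphenyl)-2,6-bis(4-methoxyphenyl)-2,3,5,6-tetrahydrobenzo[1,2-b:5,4-b′]difuran
Conditions: Pd(OAc)2 (10 mol%), SPhos (20 mol%), K3PO4, toluene/H2O, 90 °C
Reagents that add atoms: none
Why: Suzuki–Miyaura coupling; the bulky electron-rich biarylphosphine lets zerovalent palladium insert into the doubly ortho-substituted aryl triflate, and the alkenyl group transfers with retention of the E geometry.

Step 20
Reactants: 31 (2R,3R,5R,6R)-4-[(E)-2-(2,4-dimethoxyphenyl)ethenyl]-3,5-bis(3,5-dimethoxyphenyl)-2,6-bis(4-methoxyphenyl)-2,3,5,6-tetrahydrobenzo[1,2-b:5,4-b′]difuran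
Product: 32 octa-O-methyl ether of CNP0154047.1 (Ca, Cb, Cd, Ce, Cf all R)
Conditions: CF3CO2H, CH2Cl2 (0.005 M), −20 → 0 °C
Reagents that add atoms: none
Why: Intramolecular Friedel–Crafts alkylation: protonation of the alkene carbon bonded to B5 gives the cation at Cd, stabilised by the ortho and para methoxy groups of ring E (the other cation would sit next to ring B, whose oxygens are meta). An ortho carbon of a 3,5-dimethoxyphenyl ring attacks and closes the seven-membered ring; the two such rings are homotopic, so either closure gives 32. Cd is set by the ring: a model of the boat-shaped ring puts ring E pseudo-equatorial and turned away from ring B in the R epimer, and the stabilised cation allows the closure to equilibrate towards it.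

Step 21
Reactants: 32 octa-O-methyl ether of CNP0154047.1
Product: 33 CNP0154047.1 (target)
Conditions: BBr3, CH2Cl2, −78 → 25 °C; then MeOH, H2O
Reagents that add atoms: none
Why: Lewis-acid cleavage of the eight aryl methyl ethers. If Ca–O1 or Cf–O3 ionises, the cation can only re-close to the trans ring, because attack by the neighbouring resorcinol ring would form a four-membered ring and Cb, Ce and Cd are not touched.

## Compound list

1 | 2′,6′-dihydroxy-4′-methoxyacetophenone | CC(=O)c1c(O)cc(OC)cc1O | starting material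
2 | 2′-benzyloxy-6′-hydroxy-4′-methoxyacetophenone | CC(=O)c1c(O)cc(OC)cc1OCc1ccccc1 | intermediate
3 | (E)-1-(2-benzyloxy-6-hydroxy-4-methoxyphenyl)-3-(dimethylamino)prop-2-en-1-one | CN(C)/C=C/C(=O)c1c(O)cc(OC)cc1OCc1ccccc1 | intermediate (not isolated)
4 | 5-benzyloxy-7-methoxy-4H-chromen-4-one | COc1cc(OCc2ccccc2)c2c(=O)ccoc2c1 | intermediate
5 | 4-methoxyphenylboronic acid | COc1ccc(B(O)O)cc1 | starting material
6 | (2R)-5-benzyloxy-7-methoxy-2-(4-methoxyphenyl)chroman-4-one | COc1ccc([C@H]2CC(=O)c3c(OCc4ccccc4)cc(OC)cc3O2)cc1 | intermediate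
7 | (2R)-5-benzyloxy-4,7-dimethoxy-2-(4-methoxyphenyl)-2H-chromene | COc1ccc([C@H]2C=C(OC)c3c(OCc4ccccc4)cc(OC)cc3O2)cc1 | intermediate (not isolated)
8 | (2R,3R)-4-benzyloxy-6-methoxy-2-(4-methoxyphenyl)-3-(trimethoxymethyl)-2,3-dihydrobenzofuran | COc1ccc([C@@H]2Oc3cc(OC)cc(OCc4ccccc4)c3[C@H]2C(OC)(OC)OC)cc1 | intermediate (not isolated)
9 | methyl (2R,3R)-4-benzyloxy-6-methoxy-2-(4-methoxyphenyl)-2,3-dihydrobenzofuran-3-carboxylate | COc1ccc([C@@H]2Oc3cc(OC)cc(OCc4ccccc4)c3[C@H]2C(=O)OC)cc1 | intermediate
10 | methyl (2R,3R)-4-hydroxy-6-methoxy-2-(4-methoxyphenyl)-2,3-dihydrobenzofuran-3-carboxylate | COc1ccc([C@@H]2Oc3cc(OC)cc(O)c3[C@H]2C(=O)OC)cc1 | intermediate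
11 | difluoroboron chelate of 12 (boron bridging the B5 oxygen and the acetyl oxygen) | COc1ccc([C@@H]2Oc3cc(OC)c4C(C)=[O+][B-](F)(F)Oc4c3[C@H]2C(=O)OC)cc1 | intermediate (not isolated)
12 | methyl (2R,3R)-5-acetyl-4-hydroxy-6-methoxy-2-(4-methoxyphenyl)-2,3-dihydrobenzofuran-3-carboxylate | COc1ccc([C@@H]2Oc3cc(OC)c(C(C)=O)c(O)c3[C@H]2C(=O)OC)cc1 | intermediate
13 | methyl (2R,3R)-5-acetyl-6-methoxy-2-(4-methoxyphenyl)-4-(4-methylphenylsulfonyloxy)-2,3-dihydrobenzofuran-3-carboxylate | COc1ccc([C@@H]2Oc3cc(OC)c(C(C)=O)c(OS(=O)(=O)c4ccc(C)cc4)c3[C@H]2C(=O)OC)cc1 | intermediate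
14 | methyl (2R,3R)-5-acetyl-6-hydroxy-2-(4-methoxyphenyl)-4-(4-methylphenylsulfonyloxy)-2,3-dihydrobenzofuran-3-carboxylate | COc1ccc([C@@H]2Oc3cc(O)c(C(C)=O)c(OS(=O)(=O)c4ccc(C)cc4)c3[C@H]2C(=O)OC)cc1 | intermediate
15 | enaminone of 14: methyl (2R,3R)-5-[(E)-3-(dimethylamino)prop-2-enoyl]-6-hydroxy-2-(4-methoxyphenyl)-4-(4-methylphenylsulfonyloxy)-2,3-dihydrobenzofuran-3-carboxylate | COc1ccc([C@@H]2Oc3cc(O)c(C(=O)/C=C/N(C)C)c(OS(=O)(=O)c4ccc(C)cc4)c3[C@H]2C(=O)OC)cc1 | intermediate (not isolated)
16 | methyl (2R,3R)-2-(4-methoxyphenyl)-5-oxo-4-(4-methylphenylsulfonyloxy)-2,3-dihydro-5H-furo[3,2-g]chromene-3-carboxylate | COc1ccc([C@@H]2Oc3cc4occc(=O)c4c(OS(=O)(=O)c5ccc(C)cc5)c3[C@H]2C(=O)OC)cc1 | intermediate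
17 | methyl (2R,3R,7R)-2,7-bis(4-methoxyphenyl)-5-oxo-4-(4-methylphenylsulfonyloxy)-2,3,6,7-tetrahydro-5H-furo[3,2-g]chromene-3-carboxylate | COc1ccc([C@@H]2Oc3cc4O[C@@H](c5ccc(OC)cc5)CC(=O)c4c(OS(=O)(=O)c5ccc(C)cc5)c3[C@H]2C(=O)OC)cc1 | intermediate
18 | methyl (2R,3R,7R)-5-methoxy-2,7-bis(4-methoxyphenyl)-4-(4-methylphenylsulfonyloxy)-2,3-dihydro-7H-furo[3,2-g]chromene-3-carboxylate | COc1ccc([C@@H]2Oc3cc4O[C@@H](c5ccc(OC)cc5)C=C(OC)c4c(OS(=O)(=O)c5ccc(C)cc5)c3[C@H]2C(=O)OC)cc1 | intermediate (not isolated)
19 | methyl (2R,3R,5R,6R)-2,6-bis(4-methoxyphenyl)-4-(4-methylphenylsulfonyloxy)-5-(trimethoxymethyl)-2,3,5,6-tetrahydrobenzo[1,2-b:5,4-b′]difuran-3-carboxylate | COc1ccc([C@@H]2Oc3cc4O[C@@H](c5ccc(OC)cc5)[C@H](C(OC)(OC)OC)c4c(OS(=O)(=O)c5ccc(C)cc5)c3[C@H]2C(=O)OC)cc1 | intermediate (not isolated)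
20 | dimethyl (2R,3R,5R,6R)-2,6-bis(4-methoxyphenyl)-4-(4-methylphenylsulfonyloxy)-2,3,5,6-tetrahydrobenzo[1,2-b:5,4-b′]difuran-3,5-dicarboxylate | COc1ccc([C@@H]2Oc3cc4O[C@@H](c5ccc(OC)cc5)[C@H](C(=O)OC)c4c(OS(=O)(=O)c5ccc(C)cc5)c3[C@H]2C(=O)OC)cc1 | intermediate
21 | (2R,3R,5R,6R)-2,6-bis(4-methoxyphenyl)-4-(4-methylphenylsulfonyloxy)-2,3,5,6-tetrahydrobenzo[1,2-b:5,4-b′]difuran-3,5-dicarboxylic acid | COc1ccc([C@@H]2Oc3cc4O[C@@H](c5ccc(OC)cc5)[C@H](C(=O)O)c4c(OS(=O)(=O)c5ccc(C)cc5)c3[C@H]2C(=O)O)cc1 | intermediate
22 | bis(1,3-dioxoisoindolin-2-yl) (2R,3R,5R,6R)-2,6-bis(4-methoxyphenyl)-4-(4-methylphenylsulfonyloxy)-2,3,5,6-tetrahydrobenzo[1,2-b:5,4-b′]difuran-3,5-dicarboxylate | COc1ccc([C@@H]2Oc3cc4O[C@@H](c5ccc(OC)cc5)[C@H](C(=O)ON5C(=O)c6ccccc6C5=O)c4c(OS(=O)(=O)c5ccc(C)cc5)c3[C@H]2C(=O)ON2C(=O)c3ccccc3C2=O)cc1 | intermediate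
23 | 1-bromo-3,5-dimethoxybenzene | COc1cc(Br)cc(OC)c1 | starting material
24 | (3,5-dimethoxyphenyl)magnesium bromide | COc1cc([Mg]Br)cc(OC)c1 | intermediate (not isolated)
25 | (3,5-dimethoxyphenyl)zinc chloride | COc1cc([Zn]Cl)cc(OC)c1 | intermediate
26 | (2R,3R,5R,6R)-3,5-bis(3,5-dimethoxyphenyl)-2,6-bis(4-methoxyphenyl)-2,3,5,6-tetrahydrobenzo[1,2-b:5,4-b′]difuran-4-yl 4-methylbenzenesulfonate | COc1ccc([C@@H]2Oc3cc4O[C@@H](c5ccc(OC)cc5)[C@H](c5cc(OC)cc(OC)c5)c4c(OS(=O)(=O)c5ccc(C)cc5)c3[C@H]2c2cc(OC)cc(OC)c2)cc1 | intermediate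
27 | (2R,3R,5R,6R)-3,5-bis(3,5-dimethoxyphenyl)-2,6-bis(4-methoxyphenyl)-2,3,5,6-tetrahydrobenzo[1,2-b:5,4-b′]difuran-4-ol | COc1ccc([C@@H]2Oc3cc4O[C@@H](c5ccc(OC)cc5)[C@H](c5cc(OC)cc(OC)c5)c4c(O)c3[C@H]2c2cc(OC)cc(OC)c2)cc1 | intermediate
28 | (2R,3R,5R,6R)-3,5-bis(3,5-dimethoxyphenyl)-2,6-bis(4-methoxyphenyl)-2,3,5,6-tetrahydrobenzo[1,2-b:5,4-b′]difuran-4-yl trifluoromethanesulfonate | COc1ccc([C@@H]2Oc3cc4O[C@@H](c5ccc(OC)cc5)[C@H](c5cc(OC)cc(OC)c5)c4c(OS(=O)(=O)C(F)(F)F)c3[C@H]2c2cc(OC)cc(OC)c2)cc1 | intermediate
29 | 1-ethynyl-2,4-dimethoxybenzene | COc1ccc(C#C)c(OC)c1 | starting material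
30 | 2-[(E)-2-(2,4-dimethoxyphenyl)ethenyl]-4,4,5,5-tetramethyl-1,3,2-dioxaborolane | COc1ccc(/C=C/B2OC(C)(C)C(C)(C)O2)c(OC)c1 | intermediate
31 | (2R,3R,5R,6R)-4-[(E)-2-(2,4-dimethoxyphenyl)ethenyl]-3,5-bis(3,5-dimethoxyphenyl)-2,6-bis(4-methoxyphenyl)-2,3,5,6-tetrahydrobenzo[1,2-b:5,4-b′]difuran | COc1ccc([C@@H]2Oc3cc4O[C@@H](c5ccc(OC)cc5)[C@H](c5cc(OC)cc(OC)c5)c4c(/C=C/c4ccc(OC)cc4OC)c3[C@H]2c2cc(OC)cc(OC)c2)cc1 | intermediate
32 | octa-O-methyl ether of CNP0154047.1 (all five stereocentres R; ring B fused to both trans-dihydrobenzofurans and to the seven-membered ring through CH2, Cd and dimethoxy ring C) | COc1ccc([C@@H]2Oc3cc4c5c(c3[C@H]2c2cc(OC)cc(OC)c2)C[C@H](c2ccc(OC)cc2OC)c2c(OC)cc(OC)cc2[C@H]5[C@H](c2ccc(OC)cc2)O4)cc1 | intermediate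
33 | CNP0154047.1 (Ca, Cb, Cd, Ce, Cf all R) | Oc1ccc([C@@H]2Oc3cc4c5c(c3[C@H]2c2cc(O)cc(O)c2)C[C@H](c2ccc(O)cc2O)c2c(O)cc(O)cc2[C@H]5[C@H](c2ccc(O)cc2)O4)cc1 | target

## Step count and least certain steps

Total: 21 steps. Longest linear sequence: 19 steps (steps 1–13, 15–17, 19–21); steps 14 and 18 prepare the two coupling partners.

**Step 4 (key step).** The rearrangement may take another course. The 4-methoxyphenyl group on C2 is itself a good migrating group and could shift to C3 (isoflavone), or the iodinated intermediate could lose a proton (flavone). Both need no ketal and gain ground if enol ether formation is slowed by the peri benzyloxy group. The electron-rich trialkoxy ring could also be attacked by the oxidant. Step 11 repeats this reaction, so its outcome follows from step 4. Fallback, from 6 back to 9, by a Wolff ring contraction, which makes the same Cb–B6 bond without an oxidant: kinetic enolisation of 6 (LiN(SiMe3)2, THF, −78 °C) and acylation with 2,2,2-trifluoroethyl trifluoroacetate would give the 3-trifluoroacetyl flavanone F1. Diazo transfer with loss of the trifluoroacetyl group (MsN3, Et3N, MeCN) would give the 3-diazoflavanone F2. Irradiation in methanol would shift B6 to the carbene carbon and trap the ketene as the ester, expected mainly as the cis ester F3 (protonation anti to the aryl group). NaOMe in MeOH would then epimerise F3 to 9.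

**Step 15.** The planar benzylic radicals at Cb and Ce may be captured with incomplete facial selectivity (cis isomers). The alkylnickel intermediate may lose the hydrogen on Ca or Cf and aromatise to a benzofuran. The second coupling may stall after the first. Fallback, from 22 back to 26, separating radical formation from C–aryl bond formation: light-driven decarboxylative borylation of 22 (bis(catecholato)diboron, N,N-dimethylacetamide, blue light; then pinacol, Et3N) would give the trans,trans bis(pinacol boronate) F4, which can be purified as a single diastereomer. Palladium-catalysed coupling of the secondary benzylic boronates with 1-iodo-3,5-dimethoxybenzene (Pd2(dba)3, PPh3, Ag2O, K2CO3, dimethoxyethane, 85 °C), which proceeds with retention at carbon, would then give 26.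

**Step 20.** The cation may be attacked from the wrong face of Cd (epimer of 32), may alkylate another molecule, or the acid may open a dihydrobenzofuran faster than the ring closes. Fallback, from 28 back to 32, setting Cd by delivery of hydrogen instead of by C–C bond formation: Sonogashira coupling of 28 with alkyne 29 (PdCl2(PPh3)2, CuI, Et3N, DMF, 80 °C) would give the diarylalkyne F5. Acid- or gold-catalysed 7-endo hydroarylation ((Ph3P)AuNTf2 or catalytic CF3SO3H, CH2Cl2) would give the cycloheptene F6, with Cd in a ring double bond. Ionic hydrogenation (Et3SiH, CF3CO2H; hydride to the ring cation) or, for the opposite facial sense, H2 over Pd/C would then give 32.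

**Step 6.** The acetyl group may enter elsewhere (B2, or the anisyl ring). Alternatively BF3 may ionise Ca–O1, and loss of the Cb proton from that cation would erase both stereocentres before the ring re-closes. Fallback, from 10 back to 12, without strong Lewis acid: magnesium-mediated ortho-formylation (MgCl2, Et3N, paraformaldehyde, MeCN, 80 °C) is specific for the position ortho to the phenol and would give the salicylaldehyde F7. MeTi(OiPr)3 would add to the aldehyde but not to the ester, giving the carbinol F8 as a mixture of epimers. MnO2 in CH2Cl2 would oxidise the benzylic alcohol to 12.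

**Step 21.** The Lewis acid activates not only the eight methyl ethers but also the benzylic C–O bonds of both dihydrobenzofurans, so ring-opened or rearranged phenols may form, and cleavage of all eight ethers may be incomplete. Fallback, from 32 directly to 33, changing the mode of cleavage from electrophilic activation of oxygen to nucleophilic attack at the methyl carbons: NaSEt in DMF at 130 °C, followed by acidification. No Lewis acid then binds O1 or O3, and no new compound is involved.

## Further compounds

F1 | step 4 | (2R)-5-benzyloxy-7-methoxy-2-(4-methoxyphenyl)-3-(trifluoroacetyl)chroman-4-one (C3 not defined, enolised) | COc1ccc([C@H]2C(C(=O)C(F)(F)F)C(=O)c3c(OCc4ccccc4)cc(OC)cc3O2)cc1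
F2 | step 4 | (2S)-5-benzyloxy-3-diazo-7-methoxy-2-(4-methoxyphenyl)chroman-4-one (same spatial arrangement at C2 as 6; the descriptor changes with the diazo group) | COc1ccc([C@H]2C(=[N+]=[N-])C(=O)c3c(OCc4ccccc4)cc(OC)cc3O2)cc1
F3 | step 4 | methyl (2R,3S)-4-benzyloxy-6-methoxy-2-(4-methoxyphenyl)-2,3-dihydrobenzofuran-3-carboxylate (cis) | COc1ccc([C@@H]2Oc3cc(OC)cc(OCc4ccccc4)c3[C@@H]2C(=O)OC)cc1
F4 | step 15 | (2R,3R,5R,6R)-2,6-bis(4-methoxyphenyl)-3,5-bis(4,4,5,5-tetramethyl-1,3,2-dioxaborolan-2-yl)-2,3,5,6-tetrahydrobenzo[1,2-b:5,4-b′]difuran-4-yl 4-methylbenzenesulfonate | COc1ccc([C@@H]2Oc3cc4O[C@@H](c5ccc(OC)cc5)[C@H](B5OC(C)(C)C(C)(C)O5)c4c(OS(=O)(=O)c5ccc(C)cc5)c3[C@H]2B2OC(C)(C)C(C)(C)O2)cc1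
F5 | step 20 | (2R,3R,5R,6R)-4-[(2,4-dimethoxyphenyl)ethynyl]-3,5-bis(3,5-dimethoxyphenyl)-2,6-bis(4-methoxyphenyl)-2,3,5,6-tetrahydrobenzo[1,2-b:5,4-b′]difuran | COc1ccc([C@@H]2Oc3cc4O[C@@H](c5ccc(OC)cc5)[C@H](c5cc(OC)cc(OC)c5)c4c(C#Cc4ccc(OC)cc4OC)c3[C@H]2c2cc(OC)cc(OC)c2)cc1
F6 | step 20 | cycloheptene analogue of 32 with a double bond between Cd and the CH carbon on B5 | COc1ccc([C@@H]2Oc3cc4c5c(c3[C@H]2c2cc(OC)cc(OC)c2)C=C(c2ccc(OC)cc2OC)c2c(OC)cc(OC)cc2[C@H]5[C@H](c2ccc(OC)cc2)O4)cc1
F7 | step 6 | methyl (2R,3R)-5-formyl-4-hydroxy-6-methoxy-2-(4-methoxyphenyl)-2,3-dihydrobenzofuran-3-carboxylate | COc1ccc([C@@H]2Oc3cc(OC)c(C=O)c(O)c3[C@H]2C(=O)OC)cc1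
F8 | step 6 | methyl (2R,3R)-4-hydroxy-5-(1-hydroxyethyl)-6-methoxy-2-(4-methoxyphenyl)-2,3-dihydrobenzofuran-3-carboxylate (carbinol epimers) | COc1ccc([C@@H]2Oc3cc(OC)c(C(C)O)c(O)c3[C@H]2C(=O)OC)cc1
F0 | step 21 | none | none
A1 | alternative 1 | diazomethyl ketone on the benzo-fused cycloheptene that carries Cd (2,4-dimethoxyphenyl), Ce and the tert-butyldimethylsilyl ether of the Cf carbinol | [N-]=[N+]=CC(=O)C1=C[C@H]([C@H](c2ccc(OC)cc2)O[Si](C)(C)C(C)(C)C)c2cc(OC)cc(OC)c2[C@@H](c2ccc(OC)cc2OC)C1
A2 | alternative 1 | (triisopropylsilyloxy)ethyne | C#CO[Si](C(C)C)(C(C)C)C(C)C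
A3 | alternative 1 | ring-B phenol fused to the seven-membered ring (B3 hydroxyl free, B1 O-triisopropylsilyl, hydrogen at B6) | Oc1cc(O[Si](C(C)C)(C(C)C)C(C)C)cc2c1[C@H]([C@H](c1ccc(OC)cc1)O[Si](C)(C)C(C)(C)C)c1cc(OC)cc(OC)c1[C@@H](c1ccc(OC)cc1OC)C2
A4 | alternative 2 | methyl 2,8-dioxo-2H,8H-pyrano[3,2-g]chromene-5-carboxylate (ring-B bis-coumarin) | COC(=O)c1c2C=CC(=O)Oc2cc2OC(=O)C=Cc12
A5 | alternative 2 | 3,5-dimethoxyphenylboronic acid | COc1cc(B(O)O)cc(OC)c1
A6 | alternative 2 | C2-symmetric bis(4-aryl-3,4-dihydrocoumarin) on ring B | COC(=O)c1c2c(OC(=O)C[C@@H]2c4cc(OC)cc(OC)c4)cc3OC(=O)C[C@H](c4cc(OC)cc(OC)c4)c13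
A7 | alternative 3 | ring-B bis(aryldiazoacetate) with two 4-methoxybenzyl ethers and a silyloxymethyl group on B5 | CC(C)(C)[Si](C)(C)OCc1c(C(=[N+]=[N-])C(=O)OC)c(OCc2ccc(OC)cc2)cc(OCc2ccc(OC)cc2)c1C(=[N+]=[N-])C(=O)OC
A8 | alternative 3 | C2-symmetric trans,trans-bis(2-aryl-2,3-dihydrobenzofuran-3-carboxylate) on ring B | CC(C)(C)[Si](C)(C)OCc1c2c(O[C@@H](c4ccc(OC)cc4)[C@@H]2C(=O)OC)cc3O[C@@H](c4ccc(OC)cc4)[C@H](C(=O)OC)c13
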